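(The runs were computed for substances that don't exist, and the scatter is random.)

What stood in this flask at 15 d, and had anything stopped it? I began from the two runs.

| setting | Thursday's | Friday's | flask |
|---|---|---|---|
| solid substrate | 20 mM | 30 mM | 20 mM |
| gas | 11 mM (held) | 11 mM (held) | 11 mM (held) |
| remark | the very flask that is asked about, followed so far | run made earlier |  |
| time |  |  | 15 d |

| run | time / d | target / % | solid substrate / % |
|---|---|---|---|
| Thursday's | 0.833 | 31.7 | 62.4 |
| Thursday's | 1.67 | 67.0 | 26.6 |
| Thursday's | 2.50 | 93.8 | 0.1 |
| Thursday's | 4.00 | 95.8 | 0 |
| Thursday's | 5.00 | 94.9 | 0 |
| Friday's | 0.500 | 11.1 | 83.8 |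
| Friday's | 0.833 | 22.1 | 75.1 |
| Friday's | 1.67 | 46.1 | 52.5 |
| Friday's | 3.00 | 79.3 | 13.7 |
| Friday's | 6.00 | 94.8 | 0 |

(readings scatter by 1 percentage point)

- at 15 d, what has stopped the reaction, if anything has (for what has run out or reacted, a solid counts together with what of it has only dissolved) (forward and back rates have come level / it is still moving / all of the solid substrate has reacted)
- target at 15 d, in percent of the solid substrate charged

- in percentages every species weighs as the solid substrate in it: one side product counts as two
- for target the solid product is counted in
- as a solid, counted per litre of solution: solid substrate, solid product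
- at the start none of partner is dissolved
- reactions considered so far: 2 dissolved substrate -> side product; gas <-> partner; solid substrate <-> dissolved substrate; solid product <-> target; dissolved substrate + partner -> target
- at the start none of the solid substrate is in solution
- what has only dissolved of solid substrate counts as not reacted
- the reaction counts as stopped when no species that holds the solid substrate changes by six tenths of a point or more over the second half of the time

In the first instants of Thursday's run, neither partner nor substrate was dissolved, so both had to enter solution before target could form. By 0.833 d, Thursday's flask held 62.4% solid substrate and 31.7% target.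

In the middle of Thursday's run, the readings of the solid gave a fall of 8.55 mM d⁻¹ between 0.833 d and 1.67 d. Friday's flask, charged with 30 mM, lost 8.50 mM d⁻¹ between 0.833 d and 3.00 d, about the same, so I read the fall as zero-order in the solid. Dividing Thursday's 20 mM by Thursday's rate gave 2.34 d, and I called this the clearing time: the charge of solid substrate divided by the steady rate at which it goes.

The moment worth watching was therefore the last of the solid. Thursday's flask read 0.1% at 2.50 d, just after the clearing time. Later target readings were 95.8% and 94.9% on Thursday and 94.8% on Friday, a spread of 1 percentage point against a scatter of 1 point. The asked time was 6.41 clearing times, so I expected no solid and target near the mean of those readings, 95.2%.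

The forecast agreed: all of the solid substrate has reacted, with target at 95.2%, and its ground was that “No listed step consumes target, and its formation is irreversible”.

The flask gave 94.5% at 15 d: all of the solid substrate has reacted.

    2 dissolved substrate → side product (k = 18.0 M⁻¹ h⁻¹)
    gas ⇌ partner, rate k2*(csat - [partner]) (kL = 1.90 h⁻¹)
    solid substrate ⇌ dissolved substrate, rate k3*(cs3 - [dissolved substrate]) while solid is left; crystals form when [dissolved substrate] > cs3 (solubility = 1.50 mM, k = 0.480 h⁻¹)
    solid product ⇌ target, rate k4*(cs4 - [target]) while solid is left; crystals form when [target] > cs4 (solubility = 1.60 mM, k = 17.0 h⁻¹)
    dissolved substrate + partner → target (k = 42.0 M⁻¹ h⁻¹)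

At 3.00 d, later than the clearing time of 2.34 d, this flask held 0% solid substrate and 94.5% target. For a neighbour flask charged with 12 mM, I reckoned at Thursday's rate a clearing time of 1.40 d. At 15 d, ten times that, it had 0% of its charge left and target at 94.6%.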